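A direct plan would cut the ester C–O bond. Chlororesorcinol A1 would be O-methylated at one hydroxyl, the resulting phenol would be esterified with benzyl-protected orsellinic acid A2, and hydrogenolysis to depside A3 would be followed by formylation of both free positions of ring A. Its weakest steps would be:
- the mono-O-methylation of A1, which would have to tell apart two hydroxyls that differ only by an ortho chlorine against an ortho methyl group;
- the esterification, which would join a 2,6-disubstituted acid to a 2,6-disubstituted phenol and would force three protecting-group steps, the last a hydrogenolysis beside an aryl chloride;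
- the closing double formylation of A3, whose second formyl group would have to enter an already deactivated ring in hot acid.

The route disconnects ring A itself and leaves the ester alone. Ring A carries C3–C4–C5 as a 3-oxopentanedial unit (CHO on C3 and C5, OH on C4), and this unit is a γ-pyranone in open form. The key step isomerizes an aryl 2-acetyl-3-oxo-3-(4-oxo-4H-pyran-3-yl)propanoate into the target: a secondary amine unzips the pyranone, which sets free both formyl carbons, and an aldol closure of C5 on the acetyl carbon (C6) builds the hexasubstituted benzene on the finished ester. The hindered ester is therefore made early from acetylketene, no hydroxyl is protected, no formylation is needed, and the methoxy group comes from a monophenol of ring B.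

Key step: step 10

Remark: the target has no stereocentre; 2,4,5-trimethylphenol is assumed to be commercial; the β-dicarbonyl and tricarbonyl compounds 10, 13, 17 and 18 are drawn as keto tautomers although they should exist largely as chelated enols or enolates.

Step 1
Reactants: 1 2,4,5-trimethylphenol
Product: 2 2-chloro-3,4,6-trimethylphenol
Conditions: SO2Cl2 (1.05 equiv), iBu2NH (5 mol%), toluene, 20 to 60 °C
Reagents that add atoms: sulfuryl chloride, O=S(=O)(Cl)Cl
Why: Electrophilic aromatic chlorination of a phenol whose para position is blocked, so that the amine-moderated reagent should chlorinate the single free ortho carbon, the other free carbon being meta to the hydroxyl.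

Step 2
Reactants: 2 2-chloro-3,4,6-trimethylphenol
Product: 3 2-chloro-1-methoxy-3,4,6-trimethylbenzene
Conditions: MeI (1.5 equiv), K2CO3 (2 equiv), DMF, rt
Reagents that add atoms: iodomethane, CI
Why: Williamson O-methylation of the only hydroxyl group, which needs no selectivity and fixes the methoxy group of ring B beside the chlorine.

Step 3
Reactants: 3 2-chloro-1-methoxy-3,4,6-trimethylbenzene
Product: 4 1-bromo-4-chloro-3-methoxy-2,5,6-trimethylbenzene
Conditions: Br2 (1.05 equiv), FeBr3 (2 mol%), CH2Cl2, 0 °C, dark
Reagents that add atoms: bromine, BrBr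
Why: Electrophilic aromatic bromination at the only ring C–H, which is activated by two ortho methyl groups and is para to chlorine, with light excluded to avoid benzylic bromination.

Step 4
Reactants: 4 1-bromo-4-chloro-3-methoxy-2,5,6-trimethylbenzene
Product: 7 4-chloro-3-methoxy-2,5,6-trimethylphenol, via (4-chloro-3-methoxy-2,5,6-trimethylphenyl)lithium 5 (not isolated), via dimethyl (4-chloro-3-methoxy-2,5,6-trimethylphenyl)boronate 6 (not isolated)
Conditions: n-BuLi (1.05 equiv), THF, −78 °C; B(OMe)3 (1.5 equiv), −78 °C to rt; then AcOH, 30% aq. H2O2, 0 °C to rt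
Reagents that add atoms: hydrogen peroxide, OO
Why: Bromine–lithium exchange (much faster than chlorine–lithium exchange at −78 °C), borylation of the aryllithium and oxidative 1,2-shift from boron to oxygen (boronate oxidation) should place the hydroxyl between the two methyl groups.

Step 5
Reactants: 7 4-chloro-3-methoxy-2,5,6-trimethylphenol; 8 2,2,6-trimethyl-4H-1,3-dioxin-4-one
Product: 10 4-chloro-3-methoxy-2,5,6-trimethylphenyl 3-oxobutanoate, via acetylketene 9 (not isolated)
Conditions: 8 (1.5 equiv), xylene, 140 °C, acetone distilled off
Reagents that add atoms: none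
Why: Thermal retro-[4+2] cleavage of the dioxinone releases acetylketene, a small linear electrophile that is trapped even by di-ortho-substituted phenols (acetoacetylation with the diketene–acetone adduct), so the hindered ester is formed before ring A exists.

Step 6
Reactants: 11 tert-butyl 3-oxobutanoate
Product: 12 tert-butyl 2-[(dimethylamino)methylidene]-3-oxobutanoate
Conditions: Me2NCH(OMe)2 (1.2 equiv), toluene, rt to 50 °C
Reagents that add atoms: N,N-dimethylformamide dimethyl acetal, COC(OC)N(C)C
Why: Condensation of the active methylene group of a β-keto ester with an amide acetal (aminomethylenation); the carbon introduced is the future formyl carbon on C3 of ring A.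

Step 7
Reactants: 12 tert-butyl 2-[(dimethylamino)methylidene]-3-oxobutanoate
Product: 14 tert-butyl 4-oxo-4H-pyran-3-carboxylate, via tert-butyl 2-[(dimethylamino)methylidene]-3,5-dioxopentanoate 13 (not isolated)
Conditions: LiN(SiMe3)2 (2.2 equiv), THF, −78 °C; HCO2Et (1.5 equiv), −78 to 0 °C; then 1 M aq. HCl, 0 °C to rt
Reagents that add atoms: ethyl formate, CCOC=O
Why: Crossed Claisen condensation of the methyl ketone enolate of the enaminone with a formate, then acid-induced addition–elimination of the new enol oxygen at the aminomethylene carbon, should close the γ-pyranone (the known enaminone route to 4-pyranone-3-carboxylates); the formate carbon is the future formyl carbon on C5.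

Step 8
Reactants: 14 tert-butyl 4-oxo-4H-pyran-3-carboxylate
Product: 15 4-oxo-4H-pyran-3-carboxylic acid
Conditions: CF3CO2H–CH2Cl2 (1:2), rt
Reagents that add atoms: none
Why: Acidolysis of the tert-butyl ester with loss of isobutene, under which the acid-stable γ-pyranone should remain intact.

Step 9
Reactants: 15 4-oxo-4H-pyran-3-carboxylic acid; 10 4-chloro-3-methoxy-2,5,6-trimethylphenyl 3-oxobutanoate
Product: 17 4-chloro-3-methoxy-2,5,6-trimethylphenyl 2-acetyl-3-oxo-3-(4-oxo-4H-pyran-3-yl)propanoate, via 4-oxo-4H-pyran-3-carbonyl chloride 16 (not isolated)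
Conditions: 15, SOCl2 (3 equiv), toluene, 70 °C, then evaporation; 10, MgCl2 (1.1 equiv), pyridine (2.2 equiv), MeCN, 0 °C; cold 1 M aq. HCl work-up
Reagents that add atoms: none
Why: Acid chloride formation followed by C-acylation of the magnesium chelate of a β-keto ester (MgCl2–pyridine method), in which chelation directs the acyl group to carbon and the tricarbonyl product is held as its stable magnesium enolate.

Step 10
Reactants: 17 4-chloro-3-methoxy-2,5,6-trimethylphenyl 2-acetyl-3-oxo-3-(4-oxo-4H-pyran-3-yl)propanoate
Product: 20 4-chloro-3-methoxy-2,5,6-trimethylphenyl 3,5-diformyl-2,4-dihydroxy-6-methylbenzoate, via bis-enaminone 18 (not isolated), via bis(aminomethylidene)cyclohexenedione 19 (not isolated)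
Conditions: pyrrolidine (3 equiv), MeCN, 0 to 40 °C; then 2 M aq. HCl–THF, rt
Reagents that add atoms: water, O
Why: Proposed new method: pyrrolidine should add to the two unsubstituted pyranone carbons C2 and C6 (β-carbons of a doubly activated vinylogous ester) with loss of the ring oxygen as water, so that bis-enaminone 18 holds the former pyranone as an open 3-oxopentanedial unit with both future formyl carbons as vinylogous amides; the nucleophilic α-carbon of the terminal enaminone (future C5) then adds to the acetyl carbonyl (future C6), and loss of water gives dienedione 19, the bis-enamine tautomer of ring A, which aqueous acid hydrolyses to the dialdehyde. The closest known reaction types are the opening of 4-pyranones and chromones by secondary amines to enaminones, the base-induced conversion of 2,6-dialkyl-4-pyranones through 1,3,5-triketones into resorcinols, and the aldol aromatization of 3,5,7-triketo esters to resorcylates; new is that the two pyranone CH carbons end as formyl groups of the arene. Ring A closes in a 6-(enolexo)-exo-trig aldol condensation, and no stereocentre is formed. The step needs this closure to win over attack of the tricarbonyl methine carbon (future C1) on the terminal enaminone carbon, over Claisen closure on the ester and over acyl cleavage. The substrate should secure this because C1 is a tertiary carbon whose addition would give a reversible quaternary adduct, the enaminone carbons are poor electrophiles without strong acid, the ester carbonyl is shielded by the two ortho methyl groups of ring B, and the largely enolized tricarbonyl unit resists acyl cleavage by the amine. Since only the C5–C6 closure can aromatize without losing carbon, the reversible ring-chain isomers should drain into 19.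

**Compound list**
1 | 2,4,5-trimethylphenol | Cc1cc(C)c(O)cc1C | starting material
2 | 2-chloro-3,4,6-trimethylphenol | Cc1cc(C)c(O)c(Cl)c1C | intermediate
3 | 2-chloro-1-methoxy-3,4,6-trimethylbenzene | COc1c(C)cc(C)c(C)c1Cl | intermediate
4 | 1-bromo-4-chloro-3-methoxy-2,5,6-trimethylbenzene | COc1c(C)c(Br)c(C)c(C)c1Cl | intermediate
5 | (4-chloro-3-methoxy-2,5,6-trimethylphenyl)lithium | [Li]c1c(C)c(OC)c(Cl)c(C)c1C | intermediate
6 | dimethyl (4-chloro-3-methoxy-2,5,6-trimethylphenyl)boronate | COB(OC)c1c(C)c(OC)c(Cl)c(C)c1C | intermediate
7 | 4-chloro-3-methoxy-2,5,6-trimethylphenol | COc1c(C)c(O)c(C)c(C)c1Cl | intermediate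
8 | 2,2,6-trimethyl-4H-1,3-dioxin-4-one | CC1=CC(=O)OC(C)(C)O1 | starting material
9 | acetylketene (but-1-ene-1,3-dione) | CC(=O)C=C=O | intermediate
10 | 4-chloro-3-methoxy-2,5,6-trimethylphenyl 3-oxobutanoate | CC(=O)CC(=O)Oc1c(C)c(OC)c(Cl)c(C)c1C | intermediate
11 | tert-butyl 3-oxobutanoate | CC(=O)CC(=O)OC(C)(C)C | starting material
12 | tert-butyl 2-[(dimethylamino)methylidene]-3-oxobutanoate (mixture of E and Z isomers) | CC(=O)C(=CN(C)C)C(=O)OC(C)(C)C | intermediate
13 | tert-butyl 2-[(dimethylamino)methylidene]-3,5-dioxopentanoate (present as its lithium enolate) | CN(C)C=C(C(=O)OC(C)(C)C)C(=O)CC=O | intermediate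
14 | tert-butyl 4-oxo-4H-pyran-3-carboxylate | CC(C)(C)OC(=O)c1coccc1=O | intermediate
15 | 4-oxo-4H-pyran-3-carboxylic acid | O=C(O)c1coccc1=O | intermediate
16 | 4-oxo-4H-pyran-3-carbonyl chloride | O=C(Cl)c1coccc1=O | intermediate
17 | 4-chloro-3-methoxy-2,5,6-trimethylphenyl 2-acetyl-3-oxo-3-(4-oxo-4H-pyran-3-yl)propanoate | CC(=O)C(C(=O)Oc1c(C)c(OC)c(Cl)c(C)c1C)C(=O)c1coccc1=O | intermediate
18 | 4-chloro-3-methoxy-2,5,6-trimethylphenyl 2-acetyl-3,5-dioxo-7-(pyrrolidin-1-yl)-4-(pyrrolidin-1-ylmethylidene)hept-6-enoate (6E; geometry at C4 undefined) | CC(=O)C(C(=O)Oc1c(C)c(OC)c(Cl)c(C)c1C)C(=O)C(=CN1CCCC1)C(=O)/C=C/N1CCCC1 | intermediate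
19 | 4-chloro-3-methoxy-2,5,6-trimethylphenyl 2-methyl-4,6-dioxo-3,5-bis(pyrrolidin-1-ylmethylidene)cyclohex-1-ene-1-carboxylate (mixture of geometric isomers) | CC1=C(C(=O)Oc2c(C)c(OC)c(Cl)c(C)c2C)C(=O)C(=CN2CCCC2)C(=O)C1=CN1CCCC1 | intermediate
20 | 4-chloro-3-methoxy-2,5,6-trimethylphenyl 3,5-diformyl-2,4-dihydroxy-6-methylbenzoate | COc1c(C)c(OC(=O)c2c(C)c(C=O)c(O)c(C=O)c2O)c(C)c(C)c1Cl | target

Total step count: 10. Longest linear sequence: 7 steps (steps 1, 2, 3, 4, 5, 9 and 10).

**Steps most likely to fail**

Step 10 (new method).
- What may go wrong: closure of the tricarbonyl methine carbon on the terminal enaminone carbon followed by loss of the acetyl group, Claisen closure with expulsion of the phenoxide, or cleavage of a formyl carbon before ring A has formed.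
- Fallback: it uses the known dioxinone route to resorcylates and a late formylation, sets out from dioxinone 8 and phenol 7, and returns at 20.
  - Deprotonation of 8 (LiN(iPr)2, THF, −78 °C) and C-acetylation with acetyl chloride would give 2,2-dimethyl-6-(2-oxopropyl)-4H-1,3-dioxin-4-one F1.
  - The dianion of F1 would be acetylated again (N-methoxy-N-methylacetamide) to 6-(2,4-dioxopentyl)-2,2-dimethyl-4H-1,3-dioxin-4-one F2.
  - Heating F2 with 7 (toluene, 110 °C) would trap the acylketene as 4-chloro-3-methoxy-2,5,6-trimethylphenyl 3,5,7-trioxooctanoate F3.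
  - Aldol aromatization (Et3N, CH2Cl2; then HCl–MeOH) would give orsellinate A3, and Rieche formylation of both free positions (Cl2CHOMe, TiCl4, CH2Cl2) would give 20.

Step 9.
- What may go wrong: conjugate addition of the magnesium enolate to C2 of the pyranone in place of attack at the acid chloride, O-acylation, or loss of the aryloxide from the enolate of 10 by ketene formation.
- Fallback: it reverses the order of the two acylations, sets out from acid 15 and phenol 7, and returns at 17.
  - 15 would be condensed with Meldrum's acid (DCC, DMAP, CH2Cl2) to 5-[hydroxy(4-oxo-4H-pyran-3-yl)methylidene]-2,2-dimethyl-1,3-dioxane-4,6-dione F4.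
  - Thermolysis of F4 with 7 (toluene, 100 °C) would pass through the pyranonyl acylketene and give 4-chloro-3-methoxy-2,5,6-trimethylphenyl 3-oxo-3-(4-oxo-4H-pyran-3-yl)propanoate F5.
  - C-acetylation of F5 with the small electrophile acetyl chloride (MgCl2, pyridine) would give 17.

Step 7.
- What may go wrong: quenching of the enolate by proton transfer, self-condensation, attack of the amide base on the formate, or incomplete ring closure.
- Fallback: it avoids strong base, sets out from enaminone 12, and returns at 14.
  - A second aminomethylenation at the methyl ketone with tert-butoxybis(dimethylamino)methane (neat, 80 °C) would give tert-butyl 5-(dimethylamino)-2-[(dimethylamino)methylidene]-3-oxopent-4-enoate F6.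
  - Brief treatment of F6 with dilute aqueous acid would hydrolyse one enamine and close the ring by addition–elimination, the known route from 1,5-bis(dimethylamino)penta-1,4-dien-3-ones to 4-pyranones.

**Further compounds**
F1 | step 10 | 2,2-dimethyl-6-(2-oxopropyl)-4H-1,3-dioxin-4-one | CC(=O)CC1=CC(=O)OC(C)(C)O1
F2 | step 10 | 6-(2,4-dioxopentyl)-2,2-dimethyl-4H-1,3-dioxin-4-one | CC(=O)CC(=O)CC1=CC(=O)OC(C)(C)O1
F3 | step 10 | 4-chloro-3-methoxy-2,5,6-trimethylphenyl 3,5,7-trioxooctanoate | CC(=O)CC(=O)CC(=O)CC(=O)Oc1c(C)c(OC)c(Cl)c(C)c1C
F4 | step 9 | 5-[hydroxy(4-oxo-4H-pyran-3-yl)methylidene]-2,2-dimethyl-1,3-dioxane-4,6-dione | CC1(C)OC(=O)C(=C(O)c2coccc2=O)C(=O)O1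
F5 | step 9 | 4-chloro-3-methoxy-2,5,6-trimethylphenyl 3-oxo-3-(4-oxo-4H-pyran-3-yl)propanoate | O=C(CC(=O)c1coccc1=O)Oc1c(C)c(OC)c(Cl)c(C)c1C
F6 | step 7 | tert-butyl 5-(dimethylamino)-2-[(dimethylamino)methylidene]-3-oxopent-4-enoate | CN(C)/C=C/C(=O)C(=CN(C)C)C(=O)OC(C)(C)C
A1 | direct plan | 4-chloro-2,5,6-trimethylbenzene-1,3-diol | Cc1c(C)c(Cl)c(O)c(C)c1O
A2 | direct plan | 2,4-bis(benzyloxy)-6-methylbenzoic acid | Cc1cc(OCc2ccccc2)cc(OCc2ccccc2)c1C(=O)O
A3 | direct plan | 4-chloro-3-methoxy-2,5,6-trimethylphenyl 2,4-dihydroxy-6-methylbenzoate | COc1c(C)c(OC(=O)c2c(C)cc(O)cc2O)c(C)c(C)c1Cl
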